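Assumptions: the single stereocentre in the SMILES is C2 and works out as (S), the natural flavanone series. Flavanone numbering is used throughout, and TIPS = triisopropylsilyl.

## Retrosynthetic overview
1. The target 13 comes from 12 by one buffered global desilylation of the 7-O and 4'-O silyl ethers.
2. The C8 prenyl comes from a Eu(III)-catalysed para-Claisen–Cope shift of a 5-O-prenyl ether. That ether first serves as the 5-OH protecting group.
3. The C2–C1' bond and the C2 stereocentre come from a Rh(I)/chiral bisphosphine asymmetric 1,4-addition of arylboronic acid 10 to the preformed chromone 5. No chalcone or oxa-Michael closure is used.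
4. Ring order: the A ring is bought, the pyranone C ring is closed first as an achiral chromone, and the intact prenylated B ring is attached last.
5. The B-ring piece 10 comes from 4-bromophenol by ortho-C-prenylation, silylation and borylation.

## Route

**Step 1**
Reactants: 1, 2,4,6-trihydroxyacetophenone
Product: 2, 5,7-dihydroxy-4H-chromen-4-one
Conditions: HC(OEt)3 (6 equiv), 70% HClO4 (1.2 equiv), 0 °C → rt; collect the pyrylium salt; H2O, 90 °C
Reagents that add atoms: triethyl orthoformate, CCOC(OCC)OCC (supplies C2); water, O (hydrolysis of the 4-ethoxybenzopyrylium salt, C4 carbonyl O)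
Why: This is the orthoformate/benzopyrylium chromone synthesis, in which the acid-generated diethoxycarbenium ion formylates the enolised methyl ketone, an ortho OH (the two are equivalent) closes the ring, and hydrolysis gives the chromone.

**Step 2**
Reactants: 2, 5,7-dihydroxychromone
Product: 3, 5-hydroxy-7-(triisopropylsilyloxy)-4H-chromen-4-one
Conditions: TIPSCl (1.05 equiv), imidazole (2.2 equiv), DMF, 0 °C → rt
Reagents that add atoms: triisopropylsilyl chloride, CC(C)[Si](Cl)(C(C)C)C(C)C
Why: This is a chemoselective O-silylation, because the acidic unchelated 7-OH reacts while the 5-OH is held in a hydrogen bond to C4=O and stays inert to one equivalent of a bulky silyl chloride.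

**Step 3**
Reactants: 3, 5-hydroxy-7-TIPSO-chromone; 4, 3-methylbut-2-en-1-ol (prenol)
Product: 5, 5-(3-methylbut-2-enyloxy)-7-(triisopropylsilyloxy)-4H-chromen-4-one
Conditions: 4 (1.5 equiv), PPh3, DIAD, THF, 0 °C → rt
Reagents that add atoms: prenol (4), CC(C)=CCO (C5H9 unit; its OH is lost)
Why: This is a Mitsunobu etherification, whose neutral conditions alkylate the chelated phenol (pKa about 11) by SN2 at the primary allylic carbon without touching the base-labile vinylogous silyl ester at C7.

**Step 4**
Reactants: 6, 4-bromophenol; 7, 1-bromo-3-methylbut-2-ene (prenyl bromide)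
Product: 8, 4-bromo-2-(3-methylbut-2-enyl)phenol
Conditions: NaH (1.05 equiv), toluene, 0 °C; then 7 (1.0 equiv), rt
Reagents that add atoms: prenyl bromide (7), CC(C)=CCBr
Why: This is ortho-C-alkylation of a phenoxide, in which the tight, aggregated sodium phenoxide in a non-polar solvent shields oxygen and sends the allylic halide to the ortho carbon (para is blocked by Br) to give the linear prenyl group.

**Step 5**
Reactants: 8, 4-bromo-2-prenylphenol
Product: 9, [4-bromo-2-(3-methylbut-2-enyl)phenoxy]triisopropylsilane
Conditions: TIPSCl (1.2 equiv), imidazole, DMF, rt → 40 °C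
Reagents that add atoms: triisopropylsilyl chloride, CC(C)[Si](Cl)(C(C)C)C(C)C
Why: This is a standard phenol silylation, and TIPS is chosen because it survives n-BuLi and aqueous Rh catalysis and is removed together with the 7-O group at the end.

**Step 6**
Reactants: 9, aryl bromide TIPS ether
Product: 10, [3-(3-methylbut-2-enyl)-4-(triisopropylsilyloxy)phenyl]boronic acid
Conditions: B(OiPr)3 (1.5 equiv), THF–toluene, −78 °C, n-BuLi added dropwise (in situ quench); then aq NH4Cl / dilute HCl, 0 °C
Reagents that add atoms: triisopropyl borate, CC(C)OB(OC(C)C)OC(C)C (B); water, O (B–OH oxygens)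
Why: This is Li–Br exchange followed by borate trapping, where the in situ quench captures the aryllithium before it can deprotonate the benzylic/allylic CH2, and the lithium sits para to OSi so no silyl migration is possible.

**Step 7 (key step)**
Reactants: 5, 5-prenyloxy-7-TIPSO-chromone; 10, arylboronic acid (2 equiv)
Product: 11, (2S)-5-(3-methylbut-2-enyloxy)-2-[3-(3-methylbut-2-enyl)-4-(triisopropylsilyloxy)phenyl]-7-(triisopropylsilyloxy)chroman-4-one
Conditions: [RhCl(C2H4)2]2 (2.5 mol %), (S)-MeO-F12-BIPHEP [(S)-6,6'-dimethoxybiphenyl-2,2'-diyl-bis(bis(3,4,5-trifluorophenyl)phosphine)] (5.5 mol %), aq KOH (5 mol %, only enough to form Rh–OH), toluene–H2O 10:1, 30 °C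
Reagents that add atoms: none (aryl comes from 10; C3–H comes from water)
Why: This is a Hayashi–Miyaura asymmetric 1,4-addition in which the very π-acidic (S)-bisphosphine makes Ar–Rh(I) reactive enough to insert into the chromone C2=C3 bond and delivers aryl to the C2-Re face (the same quadrant model by which (S)-biaryl diphosphines give (S)-3-arylcyclohexanones, which maps onto 2S here), while fast protonolysis of the oxa-π-allyl rhodium in essentially base-free toluene prevents retro-oxa-Michael racemisation and the trisubstituted prenyl alkenes do not insert.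

**Step 8**
Reactants: 11, (2S)-5-O-prenyl flavanone
Product: 12, (2S)-5-hydroxy-8-(3-methylbut-2-enyl)-2-[3-(3-methylbut-2-enyl)-4-(triisopropylsilyloxy)phenyl]-7-(triisopropylsilyloxy)chroman-4-one
Conditions: Eu(fod)3 (10 mol %), PhCl (0.05 M), 80 °C, Ar
Reagents that add atoms: none (isomerisation)
Why: This is a Lewis-acid-accelerated para-Claisen–Cope cascade in which Eu(III), chelated by C4=O and 5-O, triggers a [3,3] shift to C6 (the only open ortho site), the crowded 6-(1,1-dimethylallyl) dienone next to OTIPS relays by a Cope [3,3] shift to the para carbon C8, and tautomerisation gives the linear 8-prenyl group and free 5-OH, with C2 uninvolved and no base present to open the ring.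

**Step 9**
Reactants: 12, bis-TIPS ether
Product: 13, euchrestaflavanone A, (2S)-5,7-dihydroxy-2-[4-hydroxy-3-(3-methylbut-2-enyl)phenyl]-8-(3-methylbut-2-enyl)chroman-4-one
Conditions: TBAF (2.5 equiv), AcOH (3.0 equiv), THF, 0 °C
Reagents that add atoms: none
Why: This is a fluoride desilylation of two aryl silyl ethers, where the AcOH buffer keeps the liberated phenols protonated so there is no phenoxide-driven ring opening and racemisation, and the absence of strong acid prevents the o-prenylphenols from cyclising to chromans.

## Compound list
1 | 2,4,6-trihydroxyacetophenone | CC(=O)c1c(O)cc(O)cc1O | starting material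
2 | 5,7-dihydroxychromone | O=c1ccoc2cc(O)cc(O)c12 | intermediate
3 | 5-hydroxy-7-TIPSO-chromone | O=c1ccoc2cc(O[Si](C(C)C)(C(C)C)C(C)C)cc(O)c12 | intermediate
4 | prenol | CC(C)=CCO | starting material
5 | 5-prenyloxy-7-TIPSO-chromone | CC(C)=CCOc1cc(O[Si](C(C)C)(C(C)C)C(C)C)cc2occc(=O)c12 | intermediate
6 | 4-bromophenol | Oc1ccc(Br)cc1 | starting material
7 | prenyl bromide | CC(C)=CCBr | starting material
8 | 4-bromo-2-prenylphenol | CC(C)=CCc1cc(Br)ccc1O | intermediate
9 | 4-bromo-2-prenylphenyl TIPS ether | CC(C)=CCc1cc(Br)ccc1O[Si](C(C)C)(C(C)C)C(C)C | intermediate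
10 | 3-prenyl-4-TIPSO-phenylboronic acid | CC(C)=CCc1cc(B(O)O)ccc1O[Si](C(C)C)(C(C)C)C(C)C | intermediate
11 | (2S)-5-O-prenyl-3'-prenyl-7,4'-bis-TIPS flavanone | CC(C)=CCc1cc([C@@H]2CC(=O)c3c(OCC=C(C)C)cc(O[Si](C(C)C)(C(C)C)C(C)C)cc3O2)ccc1O[Si](C(C)C)(C(C)C)C(C)C | intermediate
12 | (2S)-5-hydroxy-8,3'-diprenyl-7,4'-bis-TIPS flavanone | CC(C)=CCc1cc([C@@H]2CC(=O)c3c(O)cc(O[Si](C(C)C)(C(C)C)C(C)C)c(CC=C(C)C)c3O2)ccc1O[Si](C(C)C)(C(C)C)C(C)C | intermediate
13 | euchrestaflavanone A, (2S) | CC(C)=CCc1cc([C@@H]2CC(=O)c3c(O)cc(O)c(CC=C(C)C)c3O2)ccc1O | target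

## Summary
Total steps: 9. Longest linear sequence: 6 (steps 1, 2, 3, 7, 8, 9; the B-ring branch through steps 4, 5, 6, 7, 8, 9 is also 6).

Steps most likely to fail:
1. **Step 7.** The 5,7-dioxygenated chromone is a poor acceptor, the electron-rich boronic acid 10 can protodeboronate, and the Rh enolate may ring-open.
   Fallback: run the 1,4-addition racemically with an achiral Rh–diene catalyst, then obtain (S)-11 by kinetic resolution. Asymmetric transfer hydrogenation (Ru–TsDPEN, HCO2H/Et3N) reduces the (R)-ketone to the cis-flavan-4-ol and returns the (S)-ketone.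
2. **Step 8.** The cascade may stop at the 6-(1,1-dimethylallyl) stage, lose the prenyl group, or erode ee at 80 °C. Check ee by chiral HPLC before and after this step.
   Fallback: invert the order. Carry out the Claisen–Cope shift on achiral chromone 5, cap the released 5-OH as a TBS ether, and then run the asymmetric arylation on the 8-prenylchromone. This costs one extra step, and all three silyl groups come off together at the end.
3. **Step 4.** C- versus O-alkylation, over-alkylation and chroman formation can all lower the yield.
   Fallback: O-allylate 6, run a thermal aromatic Claisen rearrangement to 2-allyl-4-bromophenol, silylate, and convert allyl to prenyl by cross-metathesis with 2-methyl-2-butene (Grubbs II).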